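The beta run, at its one charge of solid substrate, cannot show whether solid substrate dissolves in proportion to the solid still lying there or at a pace set by the solution. So the beta run cannot say what a larger charge buys.

| setting | beta | Sunday's | Saturday's | Monday's | Friday's |
|---|---|---|---|---|---|
| solid substrate | 0.30 M | 0.30 M | 0.60 M | 1.2 M | 2.5 M |
| coupling partner | 1.2 M (fed, over 50 min) | 1.20 M (fed, over 50 min) | 1.20 M (fed, over 50 min) | 1.20 M (fed, over 50 min) | 1.20 M (fed, over 50 min) |
| free catalyst | 0.38 mM | 0.57 mM | 0.57 mM | 0.57 mM | 0.57 mM |
| remark | run made earlier; the fed solution adds 0.25 times the starting volume | the fed solution adds 0.25 times the starting volume | the fed solution adds 0.25 times the starting volume | the fed solution adds 0.25 times the starting volume | the fed solution adds 0.25 times the starting volume |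
| time |  | 50 min | 50 min | 50 min | 50 min |

beta run (percent of the solid substrate charged)

| time / min | product / % | solid substrate / % |
|---|---|---|
| 2.50 | 0 | 94.7 |
| 5.00 | 0.4 | 89.3 |
| 8.00 | 0 | 84.3 |
| 15.0 | 1.8 | 71.6 |
| 30.0 | 8.3 | 48.9 |

(scatter of a reading: 0.3 percentage points)

- charges are per starting volume, the dose included; the dosed solution carries all of it
- given per volume of solution although it is solid: solid substrate
- at the start none of the solid substrate is in solution
- a reading or a percentage of product counts all its forms, free or not
- the concentration of product that is asked is that of its free form alone
- "hardly changes" means that all values lie within two and a half points (for a concentration: within two and a half percent of the largest)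
- no earlier run changes the charge of free catalyst; that part of a forecast is a guess

- [product] (only what is free in solution) at the end for Sunday's, Saturday's, Monday's, Friday's, in this order
- how the row runs (rises, then falls / hardly changes / falls all the way / falls, then rises / rises all the way)

From the solid reading at 5.00 min, the beta run gives 0.00642 M min⁻¹. This is the quantity to carry: the dissolving pace, the solid substrate leaving the solid per minute and per starting volume.

Between 15.0 min and 30.0 min, the beta run lost solid at 0.00454 M min⁻¹ and made product at 0.00130 M min⁻¹. Product took less than the solid gave, so material was piling up in solution, and the row should follow how dissolving answers the charge.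

So charge Friday's 2.5 M first, beside Sunday's 0.30 M, leave feed and catalyst as they stand, and read the solid before making Saturday's or Monday's. By my reckoning, a pace proportional to the solid loses 1.64 M per starting volume from Friday's solid in 50 min. A pace set by the solution (zero order in the solid), held for that time, loses 0.321 M. I put no row on this, and that is where I differ from the forecast, which takes the first reading: "Undissolved substrate decays about first order". It gives 0.082 M, 0.155 M, 0.286 M and 0.5 M, so the row rises all the way.

The flasks give free product of 0.0723 M, 0.0723 M, 0.0723 M and 0.0723 M: the row hardly changes.

    free catalyst + product ⇌ idle complex, settled at all times (K = 3.63 M⁻¹)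
    catalyst intermediate B → free catalyst + product (k = 30.1 s⁻¹)
    coupling partner + free catalyst ⇌ catalyst intermediate A (K = 0.790 M⁻¹, k = 51.6 M⁻¹ s⁻¹)
    starting material + catalyst intermediate A ⇌ catalyst intermediate B (K = 1.07 M⁻¹, k = 2.35 M⁻¹ s⁻¹)
    free catalyst → spent catalyst (k = 1.51 × 10⁻⁶ s⁻¹)
    solid substrate ⇌ starting material, rate k6*(cs6 - [starting material]) while solid is left; crystals form when [starting material] > cs6 (solubility = 0.250 M, k = 4.43 × 10⁻⁴ s⁻¹)

At the end, starting material stands at 50.4% of Sunday's charge and 6.05% of Friday's, which is 0.151 M and 0.151 M per starting volume. Against the 0.321 M reckoned from the early dissolving pace read in the beta run and held over 50 min, Friday's solid lost 0.242 M per starting volume. Sunday's solid lost 0.242 M per starting volume.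

The data come from a simulation with made-up constants; noise was put on by code.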